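## Retrosynthetic overview

1. Ring A (unsaturated seven-membered lactone) is closed last: C1=C2 by ring-closing metathesis of a C10 vinyl group with a C4 acrylate; the C16 hydroxyl comes from enol oxidation just before.
2. The C13 methylene comes from the bridging ketone of a bicyclo[3.3.1]nonane trione; ring D is made by (3+3) annulation of methylmalonyl dichloride across C12/C14 of a ring C β-keto ester.
3. Ring C and the C8–C14 bond between two fully substituted carbons (the key bond) come from a visible-light photoredox 6-endo hydroalkylative radical cyclisation of a β-keto ester onto the tetrasubstituted C8=C9 alkene.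
4. The cyclisation precursor comes from a ring B allylic bromide and the dianion of methyl 3-oxopentanoate (C11–C12 bond).
5. Ring B with C5 and C10 comes from (S)-(+)-carvone (methylation, then vinylation trans to isopropenyl). Ring order: B (bought) → C → D → A.

Assumption: steroid-type locants are used (ring A: C1–C5 and C10, lactone oxygen between C3 and C4; ring B: C5–C10; ring C: C8, C9, C11–C14; ring D: C12–C17), and "methyl face" means the face of ring B that carries the C8 and C10 methyl groups.

## Route

Step 1
Reactants: 1 (S)-(+)-carvone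
Product: 2 (5S,6RS)-2,6-dimethyl-5-(prop-1-en-2-yl)cyclohex-2-en-1-one
Conditions: LiN(i-Pr)2, THF, −78 °C; MeI, −78 → 0 °C
Reagents that add atoms: iodomethane (CI)
Why: Kinetic α′-deprotonation of the enone and SN2 methylation (enolate alkylation) occur only at C6; the new centre is left as a mixture because it is re-enolised in step 2, and C5 is carried over from (S)-carvone.

Step 2
Reactants: 2 (5S,6RS)-2,6-dimethyl-5-(prop-1-en-2-yl)cyclohex-2-en-1-one
Product: 4 (5R,6R)-6-ethenyl-2,6-dimethyl-5-(prop-1-en-2-yl)cyclohex-2-en-1-one, via sulfoxide adduct 3 (not isolated)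
Conditions: LiN(i-Pr)2, THF, −78 °C; CH2=CHS(O)Ph, −78 → 0 °C; H2O; then toluene, 110 °C
Reagents that add atoms: phenyl vinyl sulfoxide (C=CS(=O)c1ccccc1)
Why: Michael addition of the tetrasubstituted lithium enolate to the vinyl sulfoxide (a vinyl cation equivalent) takes place on the ring face anti to the neighbouring isopropenyl group, which sets the quaternary centre (future C10) with vinyl trans to isopropenyl, and thermal syn-elimination of the sulfoxide then unveils the vinyl group.

Step 3
Reactants: 4 (5R,6R)-6-ethenyl-2,6-dimethyl-5-(prop-1-en-2-yl)cyclohex-2-en-1-one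
Product: 6 6-ethenyl-2,6-dimethyl-5-(prop-1-en-2-yl)cyclohex-1-en-1-yl trifluoromethanesulfonate (C5 and C6 as in 4), via lithium enolate 5 (not isolated)
Conditions: LiBH(s-Bu)3, THF, −78 °C; PhNTf2, −78 → 23 °C
Reagents that add atoms: N-phenylbis(trifluoromethanesulfonimide) (O=S(=O)(N(c1ccccc1)S(=O)(=O)C(F)(F)F)C(F)(F)F)
Why: Conjugate hydride reduction of the enone gives the regiodefined tetrasubstituted enolate, which is O-sulfonylated (enolate triflation) without touching a stereocentre.

Step 4
Reactants: 6 enol triflate
Product: 7 methyl 6-ethenyl-2,6-dimethyl-5-(prop-1-en-2-yl)cyclohex-1-ene-1-carboxylate (C5 and C6 as in 4)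
Conditions: Pd(OAc)2 (5 mol%), PPh3, CO (1 atm), MeOH, Et3N, DMF, 60 °C
Reagents that add atoms: carbon monoxide ([C-]#[O+]); methanol (CO)
Why: Methoxycarbonylation of the enol triflate (oxidative addition to zerovalent palladium, CO insertion, methanolysis) installs C11 and keeps the tetrasubstituted C8=C9 alkene in place.

Step 5
Reactants: 7 methyl 6-ethenyl-2,6-dimethyl-5-(prop-1-en-2-yl)cyclohex-1-ene-1-carboxylate
Product: 8 methyl 6-ethenyl-5-(2-hydroxypropan-2-yl)-2,6-dimethylcyclohex-1-ene-1-carboxylate (ring stereocentres as in 4)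
Conditions: Co(acac)2 (20 mol%), PhSiH3, O2 (1 atm), THF, 23 °C
Reagents that add atoms: dioxygen (O=O)
Why: Mukaiyama hydration (hydrogen-atom transfer from the cobalt hydride formed from Co(acac)2 and PhSiH3, O2 trapping, reduction) is Markovnikov and selective for the electron-rich 1,1-disubstituted isopropenyl group over the neopentyl vinyl group and the tetrasubstituted enoate; it gives the C4 tertiary alcohol before any radical or acid step and leaves C5 unchanged.

Step 6
Reactants: 8 methyl 6-ethenyl-5-(2-hydroxypropan-2-yl)-2,6-dimethylcyclohex-1-ene-1-carboxylate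
Product: 9 2-[2-ethenyl-3-(hydroxymethyl)-2,4-dimethylcyclohex-3-en-1-yl]propan-2-ol (ring stereocentres as in 4)
Conditions: i-Bu2AlH (3.5 equiv), CH2Cl2, −78 → 0 °C
Reagents that add atoms: none
Why: Hydride reduction of the conjugated ester (1,2-reduction) gives the primary allylic alcohol.

Step 7
Reactants: 9 2-[2-ethenyl-3-(hydroxymethyl)-2,4-dimethylcyclohex-3-en-1-yl]propan-2-ol
Product: 10 2-[3-(bromomethyl)-2-ethenyl-2,4-dimethylcyclohex-3-en-1-yl]propan-2-ol (ring stereocentres as in 4)
Conditions: CBr4, PPh3, CH2Cl2, −20 °C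
Reagents that add atoms: tetrabromomethane (BrC(Br)(Br)Br)
Why: Appel bromination converts only the primary allylic alcohol, because the tertiary carbinol is too hindered to form the oxyphosphonium salt at low temperature.

Step 8
Reactants: 10 2-[3-(bromomethyl)-2-ethenyl-2,4-dimethylcyclohex-3-en-1-yl]propan-2-ol; 11 methyl 3-oxopentanoate
Product: 12 methyl 5-[6-ethenyl-5-(2-hydroxypropan-2-yl)-2,6-dimethylcyclohex-1-en-1-yl]-4-methyl-3-oxopentanoate (ring stereocentres as in 4; chain C4 = C12, both epimers)
Conditions: 11 (3 equiv), NaH, then n-BuLi, THF, 0 °C; 10, 0 → 23 °C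
Reagents that add atoms: none
Why: The γ-carbon of the β-keto ester dianion displaces the primary allylic bromide by SN2 (Weiler dianion alkylation), the excess dianion absorbs the tertiary OH proton, and the new C12 centre is epimerisable and left as a mixture.

Step 9
Reactants: 12 methyl 5-[6-ethenyl-5-(2-hydroxypropan-2-yl)-2,6-dimethylcyclohex-1-en-1-yl]-4-methyl-3-oxopentanoate
Product: 13 methyl 5-ethenyl-6-(2-hydroxypropan-2-yl)-3,5,8a-trimethyl-2-oxodecahydronaphthalene-1-carboxylate (trans-fused; 4a-H and 5-ethenyl opposite the 5- and 8a-methyl groups; 6-substituent cis to the 5-methyl; C1/C3 epimers and enol)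
Conditions: [Ir(dF(CF3)ppy)2(dtbbpy)]PF6 (2 mol%), 2,4,6-(i-Pr)3C6H2SH (20 mol%), K3PO4 (0.5 equiv), MeCN, 450 nm LEDs, 25 °C
Reagents that add atoms: none
Why: Proposed new method: the excited trivalent iridium photocatalyst oxidises the potassium enolate of the β-keto ester to the electrophilic C14 radical, which adds 6-endo to C8 of the electron-rich tetrasubstituted C8=C9 alkene (5-exo attack at C9 is blocked by the adjacent quaternary C10) on the face opposite the axial C10 methyl; the tertiary C9 radical then takes hydrogen from the arenethiol on that same face, because the other face carries both axial methyls, so C8 and C9 are set as the trans ring fusion; the thiyl radical is reduced by divalent iridium and the thiolate is reprotonated by hydrogenphosphate or fresh substrate, which closes a redox-neutral cycle; the closest known chemistry is the Mn(OAc)3-mediated oxidative 6-endo cyclisation of unsaturated β-keto esters and photoredox/thiol hydroalkylation of terminal alkenes with 1,3-dicarbonyls, neither shown for a tetrasubstituted cycloalkene with hydrogen-atom termination.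

Step 10
Reactants: 13 tricyclic β-keto ester; 14 methylmalonyl dichloride
Product: 16 13-oxo trione (rings B/C/D of the target with C13=O, C16 unhydroxylated 15,17-dione in its enol form, C10 vinyl, C5 C(CH3)2OH; stereocentres as in the target), via silyl dienol ether 15 (not isolated)
Conditions: Me3SiOTf, Et3N, CH2Cl2, 0 °C; 14, −78 → 23 °C; then 1 M HCl, THF
Reagents that add atoms: none
Why: Effenberger-type (3+3) α,α′-annulation in which first the terminal carbon (C12) and then the central carbon (C14) of the bis(silyloxy)diene are acylated by the two acid chloride groups; the three-carbon bridge can only span C12 and C14 1,3-diaxially on the ring C face opposite the C8 methyl (the face of H9), so both bridgehead stereocentres are fixed by the existing ring fusion.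

Step 11
Reactants: 16 13-oxo trione
Product: 17 13-methylene dione (16 with C13=CH2; stereocentres as in the target)
Conditions: Ti(C5H5)2(CH3)2 (4 equiv), toluene–THF, 65 °C
Reagents that add atoms: dimethyltitanocene (C[Ti](C)(C1C=CC=C1)C1C=CC=C1)
Why: Petasis methylenation through the titanium methylidene Ti(C5H5)2(=CH2) ((2+2) cycloaddition and cycloreversion) converts the non-enolisable bridging ketone into the exocyclic methylene without an alkoxide stage that could trigger retro-Claisen cleavage, and it spares the hindered ester and the titanium-bound enolate and alkoxide.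

Step 12
Reactants: 17 13-methylene dione
Product: 18 16-hydroxy dione (17 with C16(CH3)(OH), configuration as in the target)
Conditions: m-CPBA (1.1 equiv), CH2Cl2, −20 °C
Reagents that add atoms: 3-chloroperoxybenzoic acid (OOC(=O)c1cccc(Cl)c1)
Why: Epoxidation of the β-diketone enol and ring opening (Rubottom-type α-hydroxylation) deliver oxygen to C16 from the exo face of ring D, away from the C11–C9–C8 bridge of ring C and its inward-pointing H9, which gives the C16 configuration of the target; the neopentyl vinyl group and the hindered methylene react far more slowly.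

Step 13
Reactants: 18 16-hydroxy dione
Product: 19 C4 acrylate (18 with the C4 hydroxyl esterified by prop-2-enoic acid)
Conditions: CH2=CHCOCl, Et3N, DMAP (cat.), CH2Cl2, 0 → 23 °C
Reagents that add atoms: acryloyl chloride (C=CC(=O)Cl)
Why: DMAP-catalysed acylation takes place at the more nucleophilic C4 dimethylcarbinol, whereas the C16 hydroxyl, a tertiary alcohol deactivated by two flanking carbonyl groups and hydrogen-bonded to them, is acylated far more slowly.

Step 14
Reactants: 19 C4 acrylate
Product: 20 target natural product, the ring A unsaturated seven-membered lactone formed from 19 (C10–CH=CH–C(=O)–O–C4; stereocentres as in 19)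
Conditions: [RuCl2(H2IMes)(=CH-C6H4-2-O-i-Pr)] (second-generation Hoveyda–Grubbs catalyst, 10 mol%), toluene, 80 °C
Reagents that add atoms: none
Why: Ring-closing metathesis between the C10 vinyl group and the acrylate closes the seven-membered α,β-unsaturated lactone (cis geometry enforced by the ring), and the hindered exocyclic methylene does not engage the ruthenium alkylidene.

## Compound list

1 | (S)-(+)-carvone, (5S)-2-methyl-5-(prop-1-en-2-yl)cyclohex-2-en-1-one | CC1=CC[C@@H](CC1=O)C(C)=C | starting material
2 | (5S,6RS)-2,6-dimethyl-5-(prop-1-en-2-yl)cyclohex-2-en-1-one | O=C1C(C)=CC[C@H](C(C)=C)C1C | intermediate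
3 | sulfoxide adduct, (5R,6R)-2,6-dimethyl-6-[2-(phenylsulfinyl)ethyl]-5-(prop-1-en-2-yl)cyclohex-2-en-1-one (sulfur epimers) | O=C1C(C)=CC[C@H](C(C)=C)[C@@]1(C)CCS(=O)c1ccccc1 | intermediate (not isolated)
4 | (5R,6R)-6-ethenyl-2,6-dimethyl-5-(prop-1-en-2-yl)cyclohex-2-en-1-one (vinyl trans to isopropenyl) | O=C1C(C)=CC[C@H](C(C)=C)[C@@]1(C)C=C | intermediate
5 | lithium enolate, lithium 6-ethenyl-2,6-dimethyl-5-(prop-1-en-2-yl)cyclohex-1-en-1-olate (C5, C6 as in 4) | [Li+].[O-]C1=C(C)CC[C@H](C(C)=C)[C@@]1(C)C=C | intermediate (not isolated)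
6 | 6-ethenyl-2,6-dimethyl-5-(prop-1-en-2-yl)cyclohex-1-en-1-yl trifluoromethanesulfonate (C5, C6 as in 4) | O=S(=O)(OC1=C(C)CC[C@H](C(C)=C)[C@@]1(C)C=C)C(F)(F)F | intermediate
7 | methyl 6-ethenyl-2,6-dimethyl-5-(prop-1-en-2-yl)cyclohex-1-ene-1-carboxylate (C5, C6 as in 4) | COC(=O)C1=C(C)CC[C@H](C(C)=C)[C@@]1(C)C=C | intermediate
8 | methyl 6-ethenyl-5-(2-hydroxypropan-2-yl)-2,6-dimethylcyclohex-1-ene-1-carboxylate (ring stereocentres as in 4) | COC(=O)C1=C(C)CC[C@H](C(C)(C)O)[C@@]1(C)C=C | intermediate
9 | 2-[2-ethenyl-3-(hydroxymethyl)-2,4-dimethylcyclohex-3-en-1-yl]propan-2-ol (ring stereocentres as in 4) | OCC1=C(C)CC[C@H](C(C)(C)O)[C@@]1(C)C=C | intermediate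
10 | 2-[3-(bromomethyl)-2-ethenyl-2,4-dimethylcyclohex-3-en-1-yl]propan-2-ol (ring stereocentres as in 4) | BrCC1=C(C)CC[C@H](C(C)(C)O)[C@@]1(C)C=C | intermediate
11 | methyl 3-oxopentanoate | CCC(=O)CC(=O)OC | starting material
12 | methyl 5-[6-ethenyl-5-(2-hydroxypropan-2-yl)-2,6-dimethylcyclohex-1-en-1-yl]-4-methyl-3-oxopentanoate (ring stereocentres as in 4; chain C4 epimers) | COC(=O)CC(=O)C(C)CC1=C(C)CC[C@H](C(C)(C)O)[C@@]1(C)C=C | intermediate
13 | methyl 5-ethenyl-6-(2-hydroxypropan-2-yl)-3,5,8a-trimethyl-2-oxodecahydronaphthalene-1-carboxylate (trans-fused; 4a-H and 5-ethenyl opposite the 5- and 8a-methyls; C1/C3 epimers and enol) | O=C1C(C)C[C@H]3[C@](C)(C=C)[C@@H](C(C)(C)O)CC[C@]3(C)C1C(=O)OC | intermediate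
14 | methylmalonyl dichloride (2-methylpropanedioyl dichloride) | CC(C(=O)Cl)C(=O)Cl | starting material
15 | silyl dienol ether, tris(trimethylsilyl) derivative of 13 (C12=C13 silyl enol ether, ketene silyl methyl acetal at C14, silyl ether of the C4 alcohol) | C[Si](C)(C)OC1=C(C)C[C@H]3[C@](C)(C=C)[C@@H](C(C)(C)O[Si](C)(C)C)CC[C@]3(C)C1=C(OC)O[Si](C)(C)C | intermediate (not isolated)
16 | 13-oxo trione (rings B/C/D of the target with C13=O; 15,17-dione as enol, C16 methyl; C10 vinyl; C5 C(CH3)2OH; stereocentres as in the target) | O=C1[C@@]2(C)C[C@H]3[C@](C)(C=C)[C@@H](C(C)(C)O)CC[C@]3(C)[C@]1(C(=O)OC)C(=O)C(C)=C2O | intermediate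
17 | 13-methylene dione (16 with C13=CH2) | C=C1[C@@]2(C)C[C@H]3[C@](C)(C=C)[C@@H](C(C)(C)O)CC[C@]3(C)[C@]1(C(=O)OC)C(=O)C(C)=C2O | intermediate
18 | 16-hydroxy dione (17 with C16(CH3)(OH), hydroxyl on the exo face of ring D) | C=C1[C@@]2(C)C[C@H]3[C@](C)(C=C)[C@@H](C(C)(C)O)CC[C@]3(C)[C@]1(C(=O)OC)C(=O)[C@@](C)(O)C2=O | intermediate
19 | C4 acrylate of 18 | C=C1[C@@]2(C)C[C@H]3[C@](C)(C=C)[C@@H](C(C)(C)OC(=O)C=C)CC[C@]3(C)[C@]1(C(=O)OC)C(=O)[C@@](C)(O)C2=O | intermediate
20 | target natural product: 19 with ring A closed as the seven-membered 1,2-unsaturated lactone (C10–C1H=C2H–C3(=O)–O–C4(CH3)2–C5), 16-hydroxy-13-methylene-15,17-dione, methyl ester at C14 | C=C1[C@@]2(C)C[C@H]3[C@]4(C)C=CC(=O)OC(C)(C)[C@H]4CC[C@]3(C)[C@]1(C(=O)OC)C(=O)[C@@](C)(O)C2=O | target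

## Step count and risks

Total step count: 14. Longest linear sequence: 14 steps from (S)-(+)-carvone; 11 and 14 are bought and enter directly.

The three steps most likely to fail:

Step 9 (the proposed new photochemical cyclisation). The risks are 5-exo closure, O-cyclisation of the enol, and slow hydrogen transfer to the hindered C9 radical (which also has a vinyl group on the neighbouring carbon). The fallback sets out from 12. Bromination at C14 (NBS, catalytic Mg(ClO4)2, EtOAc, 0 °C) gives methyl 2-bromo-5-[6-ethenyl-5-(2-hydroxypropan-2-yl)-2,6-dimethylcyclohex-1-en-1-yl]-4-methyl-3-oxopentanoate F1. Slow addition of Bu3SnH with AIBN in benzene at 80 °C then runs the known reductive radical cyclisation of an α-bromo β-keto ester, with bromine abstraction in place of enolate oxidation and tin hydride as the hydrogen source. The fallback rejoins the route at 13.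

Step 10 (annulation with a β-keto ester-derived diene and a substituted malonyl chloride). The risks are pyranone formation by O-acylation and low conversion at the hindered C14. The fallback sets out from 13 through the same silyl dienol ether 15, but uses unsubstituted malonyl dichloride, the classical Effenberger partner, to give the C16-unsubstituted 13-oxo trione F2. The C16 methyl is then introduced separately by C-methylation of the β-diketone (MeI, K2CO3, acetone). The fallback rejoins the route at 16.

Step 11 (methylenation of a bridging ketone flanked by two quaternary carbons). The risks are no reaction or attack at the ester. The fallback sets out from 16. Addition of the organocerium reagent from Me3SiCH2MgCl and CeCl3 (THF, −78 °C) to the bridging ketone gives the 13-hydroxy-13-(trimethylsilylmethyl) adduct F3. Acid-mediated Peterson elimination (HF·pyridine, MeCN, 0 °C) can only form the exocyclic alkene and leaves the C4 carbinol alone. The fallback rejoins the route at 17.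

## Further compounds

F1 | step 9 | methyl 2-bromo-5-[6-ethenyl-5-(2-hydroxypropan-2-yl)-2,6-dimethylcyclohex-1-en-1-yl]-4-methyl-3-oxopentanoate | COC(=O)C(Br)C(=O)C(C)CC1=C(C)CC[C@H](C(C)(C)O)[C@@]1(C)C=C
F2 | step 10 | C16-unsubstituted 13-oxo trione (16 without the C16 methyl) | O=C1[C@@]2(C)C[C@H]3[C@](C)(C=C)[C@@H](C(C)(C)O)CC[C@]3(C)[C@]1(C(=O)OC)C(=O)C=C2O
F3 | step 11 | 13-hydroxy-13-(trimethylsilylmethyl) adduct of 16 | C[Si](C)(C)CC1(O)[C@@]2(C)C[C@H]3[C@](C)(C=C)[C@@H](C(C)(C)O)CC[C@]3(C)[C@]1(C(=O)OC)C(=O)C(C)=C2O
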